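You want to know what holds most of the starting material at the end of Thursday's flask and of Friday's flask, two flasks charged alike and stopped at different times.

common to all: gas 31 mM (held)

|  | starting material | second substrate | remark | time |
|---|---|---|---|---|
| noon | 0.30 M | 0.84 M | run made earlier |  |
| dawn | 0.30 M | 1.3 M | run made earlier |  |
| dusk | 0.45 M | 0.60 M | run made earlier |  |
| Thursday's | 0.30 M | 0.600 M |  | 50 min |
| Friday's | 0.30 M | 0.600 M |  | 120 min |

| run | time / min | isomer of the product / % | target / % | starting material / % | over-reaction product / % |
|---|---|---|---|---|---|
| noon | 4.00 | 1 | 5 | 96 | 0 |
| noon | 10.0 | 1 | 4 | 94 | 2 |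
| noon | 20.0 | 0 | 8 | 87 | 1 |
| noon | 30.0 | 3 | 13 | 80 | 2 |
| dawn | 2.50 | 0 | 2 | 98 | 1 |
| dawn | 6.00 | 3 | 3 | 99 | 0 |
| dawn | 12.0 | 3 | 5 | 95 | 2 |
| dawn | 30.0 | 5 | 9 | 84 | 0 |
| dusk | 2.50 | 0 | 2 | 95 | 0 |
| dusk | 6.00 | 0 | 4 | 97 | 1 |
| dusk | 12.0 | 0 | 5 | 91 | 2 |
| dusk | 30.0 | 5 | 16 | 80 | 0 |

(scatter of a reading: 1.5 percentage points)

- at the start none of the gas is in solution

* which of these there is most of at the end, counted by the starting material in it, Thursday's (starting material / target / isomer of the product / over-reaction product)
* which of these there is most of at the end, counted by the starting material in it, Friday's (starting material / target / isomer of the product / over-reaction product)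
* amount of the one of these that there is most of at the end, in percent of the starting material charged, Thursday's
* amount of the one of these that there is most of at the end, in percent of the starting material charged, Friday's

Start from the last readings. By 30.0 min the noon run lost a fraction 0.00667 min⁻¹ of its charge per minute, and the dawn run, with more second substrate, lost less, 0.00533 min⁻¹. So I take it that the two substrates share what the held gas feeds in. If they fall together, that share holds and the loss runs on a straight line instead of an exponential. Extrapolating the line through these two scattered readings down to 0.600 M, which lies below both runs, gives a slope w = 0.00736 min⁻¹, so my estimate of a, the fraction of starting material left, is 63.2 % on Thursday's and 11.7 % on Friday's.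

Now suppose target, counted together with its isomer as T, is attacked as readily per molecule as starting material. Each small fall da then adds da to T and removes (T/a)da, which integrates to T = a·ln(1/a). The remainder is the over-reaction share o, the charge minus a and T. Thursday's gives T = 29.0 % and o = 7.80 %, so starting material leads. Friday's gives T = 25.0 % and o = 63.3 %, so over-reaction product leads.

The weak link is that equal attack. Tested on the noon run's last starting material, o gives 2.15 % against a reading of 2 %, with a scatter of 1.5 percentage points, so the reading allows the assumption without proving it.

The forecast gave starting material at 69 % for Thursday's and starting material at 41 % for Friday's, in its words “Starting material therefore probably still leads on Friday, but narrowly”. Thursday's flask holds most starting material, 60.0 %, and Friday's flask most over-reaction product, 61.6 %.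

    starting material + coupling partner → target (k = 2.70 M⁻¹ min⁻¹)
    second substrate + coupling partner → second product (k = 4.40 M⁻¹ min⁻¹)
    coupling partner + target → over-reaction product (k = 3.20 M⁻¹ min⁻¹)
    target ⇌ isomer of the product (K = 0.290, k = 0.120 min⁻¹)
    gas ⇌ coupling partner, rate k5*(csat - [coupling partner]) (kL = 0.360 min⁻¹)

Target takes the coupling partner with 3.2 M⁻¹ min⁻¹ against 2.7 M⁻¹ min⁻¹ for starting material, a selectivity factor of 1.19, where the equal attack assumed 1; on Friday's flask o stood at 63.3 % and the over-reaction product stands at 61.6 %. In the neighbour of Thursday's flask charged with 0.36 M of second substrate, 48.2 % of starting material is left, which puts o at 16.6 %, and that flask holds 15.8 % of over-reaction product.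

Readings and results come from a simulation from invented constants.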